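## Analysis of the target

Schizotenuin A (31) is a 2-arylbenzofuran. Ring A is the benzo ring (C3a, C4–C7, C7a) and ring B the furan ring (O1, C2, C3); C2 carries a 3,4-dihydroxyphenyl group, C3 a carboxyl group, C5 an (E)-propenoate chain and C7 a hydroxyl group. Both carboxyl groups (on C3 and at the end of the C5 chain) are esterified with the secondary hydroxyl of (R)-3-(3,4-dihydroxyphenyl)lactic acid. The molecule therefore has only two stereocentres, both R, in separate open side chains with no ring relating them; they are best taken unchanged from the chiral pool. Sensitive groups are three catechols and the C7 phenol (oxidation in air or base), the (E)-cinnamate double bond (which rules out hydrogenolysis at the end), and two α-acyloxy acid units whose ester links are base-labile and whose α-hydrogens can epimerise. The C3 ester is the most crowded bond: it sits between the C2 aryl group and the peri C4–H and must be formed with a secondary alcohol. The difficulties are the regiochemistry of ring A, an early and racemisation-free C3 esterification, and protecting groups that come off without touching the alkene. The strategy rests on ring A: oxygen at C7 and the side chain at C5 are meta, with hydrogen at C4 and C6. This is the resorcinol pattern that a vinylketene and an ynol ether deliver if the C5 substituent is first an oxygen, so ring B can be made first as a simple furan and ring A grown on its free C4–C5 edge.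

## Retrosynthetic reasoning

**31 ⇒ 30.** No skeletal bond is cut; the last operation removes nine benzyl groups (seven ethers, two esters) from 30. Benzyl is chosen because it survives every earlier step (acid, acyl chloride formation, light, fluoride, palladium). The forward step must cleave benzyl–oxygen bonds by Lewis-acid ionisation with a cation trap, leaving the alkene, the two secondary ester links and both stereocentres alone.

**30 ⇒ 28 + 29.** The bond between C5 of ring A and the propenoate carbon is cut. This is the only aryl–alkene bond, and cutting it releases the second lactate unit as the simple acrylate 29 and the core as the aryl triflate 28. A Heck reaction must form the bond with E geometry without epimerising either α-acyloxy ester.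

**28 ⇒ 27 ⇒ 26 ⇒ 25.** These are functional-group changes on ring A. The benzannulation delivers the two ring-A oxygens already differentiated (free phenol at C7, silyl ether at C5). Benzylation of C7, desilylation and triflation turn the C5 oxygen into the coupling handle.

**25 ⇒ 15 + 20.** This is the key disconnection. Ring A is cut at C3a–C4, C4–C5, C6–C7 and C7–C7a, which leaves the furan diazomethyl ketone 15 and the siloxyalkyne 20. The cut is made here because every substituent of ring A is then placed by the ring construction itself: the ketone carbon of 15 becomes C7 with its hydroxyl, the diazo carbon becomes C4, and 20 supplies C5 (with oxygen) and C6. The forward cascade runs through ketene 21, cyclobutenone 22, dienylketene 23 and dienone 24; it needs a regioselective [2+2] addition and ring closure onto the only free furan α-carbon.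

**15 ⇒ 13.** The bond between the acyl carbon and the diazo carbon is cut; acid 13 is activated as chloride 14 and homologated in an Arndt–Eistert-type acylation.

**13 ⇒ 11 ⇒ 7 + 9.** Ring B is opened at the bond between the ester-bearing carbon and the carboxyl-bearing carbon and at the O–CH bond. A Feist–Benary reaction of β-keto ester 7 with bromopyruvate 9 gives hydroxydihydrofuran 11; one acid treatment aromatises it (via 12) and frees the acid 13. The hindered C3 ester is thus already in place before the furan exists.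

**7 ⇒ 5 + 2; 5 ⇒ 3 + 4; 2 ⇒ 1.** The ester C–O bond of 7 is cut. The protected lactate 2 captures aroylketene 6, released thermally from the acyl Meldrum's acid 5, which comes from acid 3 and 4. This esterification needs no base, so the stereocentre of 2, obtained by benzylation of 1, is safe.

**29 ⇒ 2; 9 ⇒ 8; 20 ⇒ 16 + 17.** The remaining pieces come from simple materials: acylation of 2, tert-butyl ester formation from 8, and oxidation of lithium acetylide 18 (from 16) to ynolate 19 followed by O-silylation with 17.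

## Alternatives that were turned down

**Alternative 1:** Ring contraction of a flavanone.
- Disconnection: ring B is traced back to a pyranone; the C3–C3a bond and the ester C–O bond are formed together.
- Forward key step: photolysis of the 3-diazoflavanone A1 with alcohol 2. The aryl carbon shifts to the carbene centre, the pyranone contracts, and the ketene is captured to give the dihydrobenzofuran ester A2.
- For: the hindered ester is made by ketene capture, not by acylation. The C5 bromide is a ready Heck handle, which saves the three steps the chosen route spends on the phenol-to-triflate exchange. The route is probably a few steps shorter overall.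
- Against: the carbene centre has a hydrogen on the adjacent C2, and a 1,2-hydride shift (which aromatises the pyranone without contracting it) competes with the aryl shift. The ketene must be caught by a hindered secondary alcohol used near stoichiometry, not by a solvent alcohol. A2 forms as a mixture at C2 and C3 that must then be dehydrogenated with a strong oxidant next to electron-rich benzyl ethers.
- Comparison: Alternative 1 is stronger on step count. The chosen route gives the aromatic benzofuran directly, has no competing hydride shift, and forms the ester on an unhindered β-keto ester.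

**Alternative 2:** Biomimetic oxidative dimerisation.
- Disconnection: C3–C3a and O1–C2 are cut, giving two molecules of the protected rosmarinate A3 with one free phenol.
- Forward key step: one-electron oxidation of A3 with a silver-based oxidant; 8–5' radical coupling and quinone-methide capture give the trans-dihydrobenzofuran A4.
- For: this is clearly the shortest route. Both lactate units, the alkene and the whole carbon skeleton are in place after one step, and only dehydrogenation and debenzylation remain.
- Against: nothing in A3 steers the radical coupling except spin density, so 8–8', 8–O–4' and 5–5' modes and oligomerisation compete. A4 keeps a free, oxidisable phenol. A4 forms as two trans diastereomers because each half carries an R centre. The dihydrofuran must still be aromatised, and A3 needs a selectively mono-protected caffeic acid.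
- Comparison: Alternative 2 is stronger on step economy and convergence. The chosen route offers regiochemical control at every bond and no statistical loss of advanced material.

**Alternative 3:** Carbonylative oxypalladation.
- Disconnection: O1–C2, the C3–carboxyl bond and the ester C–O bond are cut, leading back to the o-alkynylphenol A5, which already carries the cinnamate.
- Forward key step: a divalent palladium catalyst with a quinone reoxidant under a carbonylating atmosphere closes the furan, inserts the carboxyl carbon and captures alcohol 2 to give A6, which is identical with 30.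
- For: highest convergence. A6 is one step from the target, and A5 is available by Sonogashira coupling.
- Against: this carbonylation normally runs in a simple alcohol as solvent. A hindered α-hydroxy ester at near stoichiometry is a poor partner, so protonation of the C3–palladium bond before carbonylation (plain cycloisomerisation) should dominate. The electron-rich phenol and the acrylate of A5 are both exposed to an oxidising palladium system.
- Comparison: Alternative 3 would be shorter if the step worked. The chosen route forms the C3 ester by an uncatalysed ketene capture of well-known type, so its risk lies in one pericyclic cascade whose regiochemistry is fixed by the substrate.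

Key step: step 9

Remark: compounds 1, 3, 4, 8, 16 and 17 are taken as commercial; alkyne 20 is not assumed to be commercial and is made in step 8.

## Route

Step 1
Reactants: 1 sodium (R)-3-(3,4-dihydroxyphenyl)-2-hydroxypropanoate (danshensu sodium)
Product: 2 benzyl (R)-3-[3,4-bis(benzyloxy)phenyl]-2-hydroxypropanoate
Conditions: BnBr (3.3 equiv), K2CO3, DMF, rt, argon
Reagents that add atoms: benzyl bromide, BrCc1ccccc1
Why: Williamson O-alkylation of the carboxylate and both phenoxides; carbonate does not deprotonate the secondary alcohol, which stays free, and the α-hydroxy ester should not epimerise at rt.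

Step 2
Reactants: 3 3,4-bis(benzyloxy)benzoic acid; 4 2,2-dimethyl-1,3-dioxane-4,6-dione (Meldrum's acid)
Product: 5 5-{[3,4-bis(benzyloxy)phenyl](hydroxy)methylidene}-2,2-dimethyl-1,3-dioxane-4,6-dione
Conditions: DCC, DMAP, CH2Cl2, 0 °C → rt
Reagents that add atoms: none
Why: Carbodiimide-mediated C-acylation of Meldrum's acid; the acidic product is obtained as its enol after an acid wash.

Step 3
Reactants: 5 acyl Meldrum's acid; 2 benzyl (R)-3-[3,4-bis(benzyloxy)phenyl]-2-hydroxypropanoate
Product: 7 benzyl (R)-3-[3,4-bis(benzyloxy)phenyl]-2-({3-[3,4-bis(benzyloxy)phenyl]-3-oxopropanoyl}oxy)propanoate, via aroylketene 6 (not isolated)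
Conditions: toluene, 100 °C
Reagents that add atoms: none
Why: Thermal cycloreversion of the acyl Meldrum's acid releases aroylketene 6, which the secondary alcohol captures to give the β-keto ester; no base is present and the C–O bond at the stereocentre is not touched, so the R configuration is kept.

Step 4
Reactants: 8 3-bromo-2-oxopropanoic acid (bromopyruvic acid)
Product: 9 tert-butyl 3-bromo-2-oxopropanoate
Conditions: Cl3CC(=NH)Ot-Bu, CH2Cl2/cyclohexane, rt
Reagents that add atoms: tert-butyl 2,2,2-trichloroacetimidate, CC(C)(C)OC(=N)C(Cl)(Cl)Cl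
Why: Acid-promoted tert-butylation of a carboxylic acid by the trichloroacetimidate; the strong α-keto acid catalyses its own esterification, so no base touches the bromoketone.

Step 5
Reactants: 7 β-keto ester; 9 tert-butyl 3-bromo-2-oxopropanoate
Product: 11 3-tert-butyl 4-{(R)-1-(benzyloxy)-3-[3,4-bis(benzyloxy)phenyl]-1-oxopropan-2-yl} 5-[3,4-bis(benzyloxy)phenyl]-3-hydroxy-2,3-dihydrofuran-3,4-dicarboxylate (both C3 epimers), via bromohydrin aldol adduct 10 (not isolated)
Conditions: i-Pr2NEt, THF, 0 °C → rt
Reagents that add atoms: none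
Why: Interrupted Feist–Benary reaction: the enol of 7 adds to the very electrophilic 2-oxo group of 9 (aldol), and the aryl ketone enol oxygen then displaces bromide in a 5-exo-tet closure. The hindered amine avoids quaternisation by the bromoketone and is too weak to epimerise the lactate centre; the new carbinol centre is uncontrolled and is erased in step 6.

Step 6
Reactants: 11 hydroxydihydrofuran
Product: 13 5-[3,4-bis(benzyloxy)phenyl]-4-[({(R)-1-(benzyloxy)-3-[3,4-bis(benzyloxy)phenyl]-1-oxopropan-2-yl}oxy)carbonyl]furan-3-carboxylic acid, via furan tert-butyl ester 12 (not isolated)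
Conditions: CF3CO2H/CH2Cl2 (1:3), 0 °C → rt
Reagents that add atoms: none
Why: Acid-promoted dehydration through an oxocarbenium ion aromatises the dihydrofuran, and the same acid cleaves the tert-butyl ester (acidolysis with loss of isobutene); aryl benzyl ethers, the benzyl ester and the secondary ester are stable to this acid at rt.

Step 7
Reactants: 13 furan-3-carboxylic acid
Product: 15 benzyl (R)-3-[3,4-bis(benzyloxy)phenyl]-2-({2-[3,4-bis(benzyloxy)phenyl]-4-(2-diazoacetyl)furan-3-carbonyl}oxy)propanoate, via acid chloride 14 (not isolated)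
Conditions: (COCl)2, cat. DMF, CH2Cl2, 0 °C → rt; evaporate; CH2N2 (3 equiv), Et2O/THF, 0 °C
Reagents that add atoms: diazomethane, C=[N+]=[N-]; oxalyl chloride, O=C(Cl)C(=O)Cl (its chlorine stays only in intermediate 14)
Why: Acid chloride formation followed by Arndt–Eistert-type acylation of diazomethane; excess diazomethane removes the HCl, and the conditions are neutral enough for both esters and the stereocentre.

Step 8
Reactants: 16 ethyne (acetylene); 17 triisopropylsilyl trifluoromethanesulfonate
Product: 20 (triisopropylsilyloxy)ethyne, via lithium acetylide 18 (not isolated), via lithium ethynolate 19 (not isolated)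
Conditions: HC≡CH (excess), n-BuLi, THF, −78 °C; LiOOt-Bu (from t-BuOOH and LiN(SiMe3)2, THF, −78 °C), −78 → −20 °C; then 17, −78 → 0 °C
Reagents that add atoms: lithium tert-butyl peroxide, [Li+].CC(C)(C)O[O-] (from tert-butyl hydroperoxide, CC(C)(C)OO; supplies the oxygen atom)
Why: Oxidation of a lithium acetylide at carbon by lithium tert-butyl peroxide gives the lithium ynolate, and a bulky silyl triflate silylates ynolates at oxygen; this is the usual way to siloxyalkynes, applied here to the parent acetylide, which is kept cold to avoid disproportionation.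

Step 9
Reactants: 15 furan-4-yl diazomethyl ketone; 20 (triisopropylsilyloxy)ethyne
Product: 25 benzyl (R)-3-[3,4-bis(benzyloxy)phenyl]-2-({2-[3,4-bis(benzyloxy)phenyl]-7-hydroxy-5-(triisopropylsilyloxy)benzofuran-3-carbonyl}oxy)propanoate, via furylketene 21 (not isolated), via siloxycyclobutenone 22 (not isolated), via dienylketene 23 (not isolated), via dienone tautomer 24 (not isolated)
Conditions: 20 (2.5 equiv), ClCH2CH2Cl (degassed), hν (365 nm LEDs, Pyrex), rt; then 80 °C in the dark
Reagents that add atoms: none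
Why: Photochemical Wolff rearrangement of 15 expels N2 and shifts the furan-4-yl group from the ketone carbon to the diazo carbon (forming what becomes C3a–C4) to give furylketene 21. The electron-rich unsubstituted carbon of 20 attacks the ketene carbonyl carbon and the siloxy-bearing carbon bonds to the ketene α-carbon, a regioselective [2+2] addition that forms C6–C7 and C4–C5 and gives cyclobutenone 22. On heating, 22 opens by 4π electrocyclic reaction to dienylketene 23; 6π electrocyclisation of 23 through the furan C4–C5 double bond forms C7–C7a and gives dienone 24, which tautomerises to phenol 25, so that four C–C bonds of ring A are new. The closest known reaction type is the second-generation Danheiser benzannulation of aryl and heteroaryl diazomethyl ketones with siloxyalkynes, which gives fused resorcinol monosilyl ethers. Ring A is closed by a thermal disrotatory 6π electrocyclisation (six-membered, all carbon) after the [2+2] addition and 4π opening; no new stereocentre remains, since the sp3 carbons of 22 and 24 are lost on aromatisation. The step needs regiochemistry in the [2+2] addition, secured by the polarisation of the ynol ether, and in the ring closure, secured because C5 of the furan is the only free position next to the ketene (C3 is blocked by the ester). It also needs the alkyne to outcompete the neighbouring C3 ester carbonyl and the product phenol for the ketene, which excess 20 and the separation of the light and heat stages should favour.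

Step 10
Reactants: 25 7-hydroxy-5-(triisopropylsilyloxy)benzofuran
Product: 26 benzyl (R)-2-({7-(benzyloxy)-2-[3,4-bis(benzyloxy)phenyl]-5-(triisopropylsilyloxy)benzofuran-3-carbonyl}oxy)-3-[3,4-bis(benzyloxy)phenyl]propanoate
Conditions: BnBr, K2CO3, DMF, rt
Reagents that add atoms: benzyl bromide, BrCc1ccccc1
Why: Williamson benzylation of the only free phenol; the aryl triisopropylsilyl ether is stable to dry carbonate, and the mild base at rt should not epimerise the α-acyloxy ester.

Step 11
Reactants: 26 7-benzyloxy-5-silyloxybenzofuran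
Product: 27 benzyl (R)-2-({7-(benzyloxy)-2-[3,4-bis(benzyloxy)phenyl]-5-hydroxybenzofuran-3-carbonyl}oxy)-3-[3,4-bis(benzyloxy)phenyl]propanoate
Conditions: Bu4NF, AcOH, THF, 0 °C
Reagents that add atoms: none
Why: Fluoride cleavage of the aryl silyl ether; buffering with acetic acid keeps the medium non-basic, so the benzyl ester and both α-acyloxy ester units are spared.

Step 12
Reactants: 27 5-hydroxybenzofuran
Product: 28 benzyl (R)-2-({7-(benzyloxy)-2-[3,4-bis(benzyloxy)phenyl]-5-{[(trifluoromethyl)sulfonyl]oxy}benzofuran-3-carbonyl}oxy)-3-[3,4-bis(benzyloxy)phenyl]propanoate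
Conditions: PhNTf2, Et3N, cat. DMAP, CH2Cl2, rt
Reagents that add atoms: N-phenylbis(trifluoromethanesulfonimide), O=S(=O)(N(c1ccccc1)S(=O)(=O)C(F)(F)F)C(F)(F)F
Why: Sulfonylation of the single free phenol with a mild triflyl donor; no other nucleophilic site is present.

Step 13
Reactants: 2 benzyl (R)-3-[3,4-bis(benzyloxy)phenyl]-2-hydroxypropanoate
Product: 29 benzyl (R)-2-(acryloyloxy)-3-[3,4-bis(benzyloxy)phenyl]propanoate
Conditions: CH2=CHCOCl, Et3N, CH2Cl2, −20 → 0 °C
Reagents that add atoms: acryloyl chloride, C=CC(=O)Cl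
Why: O-acylation of a secondary alcohol by an acid chloride; the C–O bond at the stereocentre is not broken, so the R configuration is kept.

Step 14
Reactants: 28 aryl triflate; 29 acrylate
Product: 30 benzyl (R)-2-{[(E)-3-(7-(benzyloxy)-3-{[(R)-1-(benzyloxy)-3-(3,4-bis(benzyloxy)phenyl)-1-oxopropan-2-yl]oxycarbonyl}-2-[3,4-bis(benzyloxy)phenyl]benzofuran-5-yl)prop-2-enoyl]oxy}-3-[3,4-bis(benzyloxy)phenyl]propanoate (nonabenzyl schizotenuin A)
Conditions: Pd(OAc)2 (5 mol %), dppp (6 mol %), Et3N, DMF, 80 °C
Reagents that add atoms: none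
Why: Heck reaction: oxidative addition of the aryl triflate to zerovalent palladium formed in situ, syn insertion of the acrylate at its unsubstituted terminus and syn β-hydride elimination give the (E)-cinnamate; no stereocentre is touched.

Step 15
Reactants: 30 nonabenzyl schizotenuin A
Product: 31 schizotenuin A
Conditions: BCl3 (1 M in CH2Cl2, 25 equiv), C6HMe5 (30 equiv), CH2Cl2, −78 → 0 °C; then H2O
Reagents that add atoms: none
Why: Lewis-acid debenzylation: BCl3 ionises the benzyl–oxygen bonds of the aryl ethers and benzyl esters, and pentamethylbenzene traps the benzyl cations by Friedel–Crafts alkylation. The alkene is inert, and the secondary ester C–O bonds lie next to a carboxyl group and do not ionise, so both R centres are kept.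

## Compound list

1 | sodium (R)-3-(3,4-dihydroxyphenyl)-2-hydroxypropanoate (danshensu sodium) | O[C@H](Cc1ccc(O)c(O)c1)C(=O)[O-].[Na+] | starting material
2 | benzyl (R)-3-[3,4-bis(benzyloxy)phenyl]-2-hydroxypropanoate | O[C@H](Cc1ccc(OCc2ccccc2)c(OCc2ccccc2)c1)C(=O)OCc1ccccc1 | intermediate
3 | 3,4-bis(benzyloxy)benzoic acid | O=C(O)c1ccc(OCc2ccccc2)c(OCc2ccccc2)c1 | starting material
4 | 2,2-dimethyl-1,3-dioxane-4,6-dione (Meldrum's acid) | CC1(C)OC(=O)CC(=O)O1 | starting material
5 | 5-{[3,4-bis(benzyloxy)phenyl](hydroxy)methylidene}-2,2-dimethyl-1,3-dioxane-4,6-dione | CC1(C)OC(=O)C(=C(O)c2ccc(OCc3ccccc3)c(OCc3ccccc3)c2)C(=O)O1 | intermediate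
6 | 3-[3,4-bis(benzyloxy)phenyl]-3-oxoprop-1-en-1-one (aroylketene) | O=C=CC(=O)c1ccc(OCc2ccccc2)c(OCc2ccccc2)c1 | intermediate (not isolated)
7 | benzyl (R)-3-[3,4-bis(benzyloxy)phenyl]-2-({3-[3,4-bis(benzyloxy)phenyl]-3-oxopropanoyl}oxy)propanoate | O=C(CC(=O)O[C@H](Cc1ccc(OCc2ccccc2)c(OCc2ccccc2)c1)C(=O)OCc1ccccc1)c1ccc(OCc2ccccc2)c(OCc2ccccc2)c1 | intermediate
8 | 3-bromo-2-oxopropanoic acid (bromopyruvic acid) | O=C(O)C(=O)CBr | starting material
9 | tert-butyl 3-bromo-2-oxopropanoate | CC(C)(C)OC(=O)C(=O)CBr | intermediate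
10 | 1-{(R)-1-(benzyloxy)-3-[3,4-bis(benzyloxy)phenyl]-1-oxopropan-2-yl} 4-tert-butyl 2-[3,4-bis(benzyloxy)benzoyl]-3-(bromomethyl)-3-hydroxybutanedioate (mixture at C2 and C3) | O=C(c1ccc(OCc2ccccc2)c(OCc2ccccc2)c1)C(C(=O)O[C@H](Cc1ccc(OCc2ccccc2)c(OCc2ccccc2)c1)C(=O)OCc1ccccc1)C(O)(CBr)C(=O)OC(C)(C)C | intermediate (not isolated)
11 | 3-tert-butyl 4-{(R)-1-(benzyloxy)-3-[3,4-bis(benzyloxy)phenyl]-1-oxopropan-2-yl} 5-[3,4-bis(benzyloxy)phenyl]-3-hydroxy-2,3-dihydrofuran-3,4-dicarboxylate (both C3 epimers) | OC1(C(=O)OC(C)(C)C)COC(c2ccc(OCc3ccccc3)c(OCc3ccccc3)c2)=C1C(=O)O[C@H](Cc1ccc(OCc2ccccc2)c(OCc2ccccc2)c1)C(=O)OCc1ccccc1 | intermediate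
12 | 4-tert-butyl 3-{(R)-1-(benzyloxy)-3-[3,4-bis(benzyloxy)phenyl]-1-oxopropan-2-yl} 2-[3,4-bis(benzyloxy)phenyl]furan-3,4-dicarboxylate | CC(C)(C)OC(=O)c1coc(-c2ccc(OCc3ccccc3)c(OCc3ccccc3)c2)c1C(=O)O[C@H](Cc1ccc(OCc2ccccc2)c(OCc2ccccc2)c1)C(=O)OCc1ccccc1 | intermediate (not isolated)
13 | 5-[3,4-bis(benzyloxy)phenyl]-4-[({(R)-1-(benzyloxy)-3-[3,4-bis(benzyloxy)phenyl]-1-oxopropan-2-yl}oxy)carbonyl]furan-3-carboxylic acid | OC(=O)c1coc(-c2ccc(OCc3ccccc3)c(OCc3ccccc3)c2)c1C(=O)O[C@H](Cc1ccc(OCc2ccccc2)c(OCc2ccccc2)c1)C(=O)OCc1ccccc1 | intermediate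
14 | benzyl (R)-3-[3,4-bis(benzyloxy)phenyl]-2-({2-[3,4-bis(benzyloxy)phenyl]-4-(chlorocarbonyl)furan-3-carbonyl}oxy)propanoate | ClC(=O)c1coc(-c2ccc(OCc3ccccc3)c(OCc3ccccc3)c2)c1C(=O)O[C@H](Cc1ccc(OCc2ccccc2)c(OCc2ccccc2)c1)C(=O)OCc1ccccc1 | intermediate (not isolated)
15 | benzyl (R)-3-[3,4-bis(benzyloxy)phenyl]-2-({2-[3,4-bis(benzyloxy)phenyl]-4-(2-diazoacetyl)furan-3-carbonyl}oxy)propanoate | [N-]=[N+]=CC(=O)c1coc(-c2ccc(OCc3ccccc3)c(OCc3ccccc3)c2)c1C(=O)O[C@H](Cc1ccc(OCc2ccccc2)c(OCc2ccccc2)c1)C(=O)OCc1ccccc1 | intermediate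
16 | ethyne (acetylene) | C#C | starting material
17 | triisopropylsilyl trifluoromethanesulfonate | CC(C)[Si](C(C)C)(C(C)C)OS(=O)(=O)C(F)(F)F | starting material
18 | lithium acetylide | [Li+].[C-]#C | intermediate (not isolated)
19 | lithium ethynolate | [Li+].[O-]C#C | intermediate (not isolated)
20 | (triisopropylsilyloxy)ethyne | C#CO[Si](C(C)C)(C(C)C)C(C)C | intermediate
21 | benzyl (R)-3-[3,4-bis(benzyloxy)phenyl]-2-({2-[3,4-bis(benzyloxy)phenyl]-4-(2-oxoethenyl)furan-3-carbonyl}oxy)propanoate (furylketene) | O=C=Cc1coc(-c2ccc(OCc3ccccc3)c(OCc3ccccc3)c2)c1C(=O)O[C@H](Cc1ccc(OCc2ccccc2)c(OCc2ccccc2)c1)C(=O)OCc1ccccc1 | intermediate (not isolated)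
22 | benzyl (R)-3-[3,4-bis(benzyloxy)phenyl]-2-({2-[3,4-bis(benzyloxy)phenyl]-4-[4-oxo-2-(triisopropylsilyloxy)cyclobut-2-en-1-yl]furan-3-carbonyl}oxy)propanoate (both epimers at the ring carbon) | O=C1C=C(O[Si](C(C)C)(C(C)C)C(C)C)C1c1coc(-c2ccc(OCc3ccccc3)c(OCc3ccccc3)c2)c1C(=O)O[C@H](Cc1ccc(OCc2ccccc2)c(OCc2ccccc2)c1)C(=O)OCc1ccccc1 | intermediate (not isolated)
23 | benzyl (R)-3-[3,4-bis(benzyloxy)phenyl]-2-({2-[3,4-bis(benzyloxy)phenyl]-4-[4-oxo-2-(triisopropylsilyloxy)buta-1,3-dien-1-yl]furan-3-carbonyl}oxy)propanoate (ketene and furan on the same side of the C=C bond) | O=C=C/C(O[Si](C(C)C)(C(C)C)C(C)C)=C\c1coc(-c2ccc(OCc3ccccc3)c(OCc3ccccc3)c2)c1C(=O)O[C@H](Cc1ccc(OCc2ccccc2)c(OCc2ccccc2)c1)C(=O)OCc1ccccc1 | intermediate (not isolated)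
24 | benzyl (R)-3-[3,4-bis(benzyloxy)phenyl]-2-({2-[3,4-bis(benzyloxy)phenyl]-7-oxo-5-(triisopropylsilyloxy)-7,7a-dihydrobenzofuran-3-carbonyl}oxy)propanoate (both C7a epimers) | O=C1C=C(O[Si](C(C)C)(C(C)C)C(C)C)C=C2C(C(=O)O[C@H](Cc3ccc(OCc4ccccc4)c(OCc4ccccc4)c3)C(=O)OCc3ccccc3)=C(c3ccc(OCc4ccccc4)c(OCc4ccccc4)c3)OC12 | intermediate (not isolated)
25 | benzyl (R)-3-[3,4-bis(benzyloxy)phenyl]-2-({2-[3,4-bis(benzyloxy)phenyl]-7-hydroxy-5-(triisopropylsilyloxy)benzofuran-3-carbonyl}oxy)propanoate | Oc1cc(O[Si](C(C)C)(C(C)C)C(C)C)cc2c(C(=O)O[C@H](Cc3ccc(OCc4ccccc4)c(OCc4ccccc4)c3)C(=O)OCc3ccccc3)c(-c3ccc(OCc4ccccc4)c(OCc4ccccc4)c3)oc12 | intermediate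
26 | benzyl (R)-2-({7-(benzyloxy)-2-[3,4-bis(benzyloxy)phenyl]-5-(triisopropylsilyloxy)benzofuran-3-carbonyl}oxy)-3-[3,4-bis(benzyloxy)phenyl]propanoate | O(Cc1ccccc1)c1cc(O[Si](C(C)C)(C(C)C)C(C)C)cc2c(C(=O)O[C@H](Cc3ccc(OCc4ccccc4)c(OCc4ccccc4)c3)C(=O)OCc3ccccc3)c(-c3ccc(OCc4ccccc4)c(OCc4ccccc4)c3)oc12 | intermediate
27 | benzyl (R)-2-({7-(benzyloxy)-2-[3,4-bis(benzyloxy)phenyl]-5-hydroxybenzofuran-3-carbonyl}oxy)-3-[3,4-bis(benzyloxy)phenyl]propanoate | O(Cc1ccccc1)c1cc(O)cc2c(C(=O)O[C@H](Cc3ccc(OCc4ccccc4)c(OCc4ccccc4)c3)C(=O)OCc3ccccc3)c(-c3ccc(OCc4ccccc4)c(OCc4ccccc4)c3)oc12 | intermediate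
28 | benzyl (R)-2-({7-(benzyloxy)-2-[3,4-bis(benzyloxy)phenyl]-5-{[(trifluoromethyl)sulfonyl]oxy}benzofuran-3-carbonyl}oxy)-3-[3,4-bis(benzyloxy)phenyl]propanoate | O(Cc1ccccc1)c1cc(OS(=O)(=O)C(F)(F)F)cc2c(C(=O)O[C@H](Cc3ccc(OCc4ccccc4)c(OCc4ccccc4)c3)C(=O)OCc3ccccc3)c(-c3ccc(OCc4ccccc4)c(OCc4ccccc4)c3)oc12 | intermediate
29 | benzyl (R)-2-(acryloyloxy)-3-[3,4-bis(benzyloxy)phenyl]propanoate | C=CC(=O)O[C@H](Cc1ccc(OCc2ccccc2)c(OCc2ccccc2)c1)C(=O)OCc1ccccc1 | intermediate
30 | nonabenzyl schizotenuin A (seven benzyl ethers, two benzyl esters; E alkene; both lactate centres R) | O=C(/C=C/c1cc(OCc4ccccc4)c2oc(-c3ccc(OCc4ccccc4)c(OCc4ccccc4)c3)c(C(=O)O[C@H](Cc3ccc(OCc4ccccc4)c(OCc4ccccc4)c3)C(=O)OCc3ccccc3)c2c1)O[C@H](Cc1ccc(OCc2ccccc2)c(OCc2ccccc2)c1)C(=O)OCc1ccccc1 | intermediate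
31 | schizotenuin A | O=C(/C=C/c1cc(O)c2oc(-c3ccc(O)c(O)c3)c(C(=O)O[C@H](Cc3ccc(O)c(O)c3)C(=O)O)c2c1)O[C@H](Cc1ccc(O)c(O)c1)C(=O)O | target

## Step count and least certain steps

Total step count: 15. Longest linear sequence: 11 steps (steps 1, 3, 5, 6, 7, 9, 10, 11, 12, 14, 15, from 1 to 31).

**Step 9 (key step).** The arylfuran chromophore may absorb most of the light and slow the Wolff rearrangement. The ketene may be captured by the neighbouring C3 ester carbonyl oxygen, or acylate phenol that forms early under irradiation. The siloxyalkyne may be hydrolysed by traces of acid. Fallback, from 15 back to 25, makes the same ketene without light. A rearrangement of 15 catalysed by AgO2CPh with Et3N in aqueous THF in the dark (Arndt–Eistert homologation) gives 2-{5-[3,4-bis(benzyloxy)phenyl]-4-[({(R)-1-(benzyloxy)-3-[3,4-bis(benzyloxy)phenyl]-1-oxopropan-2-yl}oxy)carbonyl]furan-3-yl}acetic acid F1. Oxalyl chloride converts it into the acid chloride F2. Slow addition of Et3N to F2 and 20 in toluene at 80 °C dehydrochlorinates F2 to ketene 21, which enters the same [2+2], 4π, 6π sequence and gives 25.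

**Step 8.** Lithium acetylide may disproportionate to Li2C2 and acetylene before it is oxidised. The parent ynolate may be silylated at carbon (giving a silylketene) and not at oxygen. The volatile product may be lost on isolation. Fallback, from 17 back to 20, reaches the alkyne by elimination, not through an ynolate. n-BuLi cleaves tetrahydrofuran at rt to ethene and lithium ethenolate F3, which 17 silylates to triisopropyl(vinyloxy)silane F4. Bromine at −78 °C gives (1,2-dibromoethoxy)triisopropylsilane F5, and Et3N removes HBr to give (Z)-(2-bromoethenyloxy)triisopropylsilane F6. Two equivalents of LiN(i-Pr)2 at −78 °C eliminate HBr and give lithium (triisopropylsilyloxy)ethynide F7, which water protonates to 20.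

**Step 15.** The benzyl esters may be cleaved more slowly than the aryl ethers, leaving partly protected material. Benzyl cations may alkylate the electron-rich rings despite the scavenger. The free catechols may oxidise in air during work-up. Fallback, from 28 (with 2 and 4) to 31, removes the benzyl groups by hydrogenolysis before the alkene exists and forms the alkene last. The triflate 28 is converted into aldehyde F8 as in the fallback for step 14. Hydrogenolysis of F8 (H2, Pd on carbon, EtOAc/THF) gives (R)-3-(3,4-dihydroxyphenyl)-2-{[2-(3,4-dihydroxyphenyl)-5-formyl-7-hydroxybenzofuran-3-carbonyl]oxy}propanoic acid F10. Heating 2 with 4 in toluene gives the malonic half ester 3-({(R)-1-(benzyloxy)-3-[3,4-bis(benzyloxy)phenyl]-1-oxopropan-2-yl}oxy)-3-oxopropanoic acid F11, and hydrogenolysis gives (R)-2-[(carboxyacetyl)oxy]-3-(3,4-dihydroxyphenyl)propanoic acid F12. Knoevenagel–Doebner condensation of F10 with F12 (pyridine, cat. piperidine, 60 °C), which tolerates free phenols and acids, gives the (E)-cinnamate 31 with loss of CO2.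

**Step 14.** Oxidative addition to the electron-rich triflate may be slow, so that hydrolysis of the triflate back to the phenol or polymerisation of the acrylate takes over. Prolonged heating with amine may epimerise an α-acyloxy ester. Fallback, from 28 (with 2) back to 30, replaces the coupling by an olefination. Reductive carbonylation of 28 (Pd(OAc)2, dppp, CO, Et3SiH, Et3N, DMF, 70 °C) gives benzyl (R)-2-({7-(benzyloxy)-2-[3,4-bis(benzyloxy)phenyl]-5-formylbenzofuran-3-carbonyl}oxy)-3-[3,4-bis(benzyloxy)phenyl]propanoate F8. Esterification of 2 with diethylphosphonoacetic acid (DCC, DMAP) gives benzyl (R)-3-[3,4-bis(benzyloxy)phenyl]-2-{[2-(diethoxyphosphoryl)acetyl]oxy}propanoate F9. Horner–Wadsworth–Emmons reaction of F8 with F9 under Masamune–Roush conditions (LiCl, i-Pr2NEt, MeCN, rt) gives 30 with E geometry.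

## Further compounds

F1 | step 9 | 2-{5-[3,4-bis(benzyloxy)phenyl]-4-[({(R)-1-(benzyloxy)-3-[3,4-bis(benzyloxy)phenyl]-1-oxopropan-2-yl}oxy)carbonyl]furan-3-yl}acetic acid | OC(=O)Cc1coc(-c2ccc(OCc3ccccc3)c(OCc3ccccc3)c2)c1C(=O)O[C@H](Cc1ccc(OCc2ccccc2)c(OCc2ccccc2)c1)C(=O)OCc1ccccc1
F2 | step 9 | benzyl (R)-3-[3,4-bis(benzyloxy)phenyl]-2-({2-[3,4-bis(benzyloxy)phenyl]-4-(2-chloro-2-oxoethyl)furan-3-carbonyl}oxy)propanoate | ClC(=O)Cc1coc(-c2ccc(OCc3ccccc3)c(OCc3ccccc3)c2)c1C(=O)O[C@H](Cc1ccc(OCc2ccccc2)c(OCc2ccccc2)c1)C(=O)OCc1ccccc1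
F3 | step 8 | lithium ethenolate | [Li+].[O-]C=C
F4 | step 8 | triisopropyl(vinyloxy)silane | C=CO[Si](C(C)C)(C(C)C)C(C)C
F5 | step 8 | (1,2-dibromoethoxy)triisopropylsilane | BrCC(Br)O[Si](C(C)C)(C(C)C)C(C)C
F6 | step 8 | (Z)-(2-bromoethenyloxy)triisopropylsilane | Br/C=C\O[Si](C(C)C)(C(C)C)C(C)C
F7 | step 8 | lithium (triisopropylsilyloxy)ethynide | [Li+].[C-]#CO[Si](C(C)C)(C(C)C)C(C)C
F8 | step 14 | benzyl (R)-2-({7-(benzyloxy)-2-[3,4-bis(benzyloxy)phenyl]-5-formylbenzofuran-3-carbonyl}oxy)-3-[3,4-bis(benzyloxy)phenyl]propanoate | O=Cc1cc(OCc2ccccc2)c2oc(-c3ccc(OCc4ccccc4)c(OCc4ccccc4)c3)c(C(=O)O[C@H](Cc3ccc(OCc4ccccc4)c(OCc4ccccc4)c3)C(=O)OCc3ccccc3)c2c1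
F9 | step 14 | benzyl (R)-3-[3,4-bis(benzyloxy)phenyl]-2-{[2-(diethoxyphosphoryl)acetyl]oxy}propanoate | CCOP(=O)(CC(=O)O[C@H](Cc1ccc(OCc2ccccc2)c(OCc2ccccc2)c1)C(=O)OCc1ccccc1)OCC
F10 | step 15 | (R)-3-(3,4-dihydroxyphenyl)-2-{[2-(3,4-dihydroxyphenyl)-5-formyl-7-hydroxybenzofuran-3-carbonyl]oxy}propanoic acid | O=Cc1cc(O)c2oc(-c3ccc(O)c(O)c3)c(C(=O)O[C@H](Cc3ccc(O)c(O)c3)C(=O)O)c2c1
F11 | step 15 | 3-({(R)-1-(benzyloxy)-3-[3,4-bis(benzyloxy)phenyl]-1-oxopropan-2-yl}oxy)-3-oxopropanoic acid | OC(=O)CC(=O)O[C@H](Cc1ccc(OCc2ccccc2)c(OCc2ccccc2)c1)C(=O)OCc1ccccc1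
F12 | step 15 | (R)-2-[(carboxyacetyl)oxy]-3-(3,4-dihydroxyphenyl)propanoic acid | OC(=O)CC(=O)O[C@H](Cc1ccc(O)c(O)c1)C(=O)O
A1 | alternative 1 | 8-(benzyloxy)-2-[3,4-bis(benzyloxy)phenyl]-6-bromo-3-diazochroman-4-one (racemic at C2) | [N-]=[N+]=C1C(=O)c2cc(Br)cc(OCc3ccccc3)c2OC1c1ccc(OCc2ccccc2)c(OCc2ccccc2)c1
A2 | alternative 1 | benzyl (R)-3-[3,4-bis(benzyloxy)phenyl]-2-({7-(benzyloxy)-2-[3,4-bis(benzyloxy)phenyl]-5-bromo-2,3-dihydrobenzofuran-3-carbonyl}oxy)propanoate (mixture at C2 and C3) | Brc1cc(OCc4ccccc4)c2OC(c3ccc(OCc4ccccc4)c(OCc4ccccc4)c3)C(C(=O)O[C@H](Cc3ccc(OCc4ccccc4)c(OCc4ccccc4)c3)C(=O)OCc3ccccc3)c2c1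
A3 | alternative 2 | benzyl (R)-2-{[(E)-3-(3-(benzyloxy)-4-hydroxyphenyl)prop-2-enoyl]oxy}-3-[3,4-bis(benzyloxy)phenyl]propanoate | O=C(/C=C/c1ccc(O)c(OCc2ccccc2)c1)O[C@H](Cc1ccc(OCc2ccccc2)c(OCc2ccccc2)c1)C(=O)OCc1ccccc1
A4 | alternative 2 | octabenzyl trans-2,3-dihydro schizotenuin A with the 4-hydroxyl of the 2-aryl ring free (one of the two trans diastereomers drawn) | O=C(/C=C/c1cc(OCc4ccccc4)c2O[C@@H](c3ccc(O)c(OCc4ccccc4)c3)[C@H](C(=O)O[C@H](Cc3ccc(OCc4ccccc4)c(OCc4ccccc4)c3)C(=O)OCc3ccccc3)c2c1)O[C@H](Cc1ccc(OCc2ccccc2)c(OCc2ccccc2)c1)C(=O)OCc1ccccc1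
A5 | alternative 3 | benzyl (R)-2-{[(E)-3-(3-(benzyloxy)-5-{[3,4-bis(benzyloxy)phenyl]ethynyl}-4-hydroxyphenyl)prop-2-enoyl]oxy}-3-[3,4-bis(benzyloxy)phenyl]propanoate | O=C(/C=C/c1cc(OCc2ccccc2)c(O)c(C#Cc2ccc(OCc3ccccc3)c(OCc3ccccc3)c2)c1)O[C@H](Cc1ccc(OCc2ccccc2)c(OCc2ccccc2)c1)C(=O)OCc1ccccc1
A6 | alternative 3 | nonabenzyl schizotenuin A (identical with 30) | O=C(/C=C/c1cc(OCc4ccccc4)c2oc(-c3ccc(OCc4ccccc4)c(OCc4ccccc4)c3)c(C(=O)O[C@H](Cc3ccc(OCc4ccccc4)c(OCc4ccccc4)c3)C(=O)OCc3ccccc3)c2c1)O[C@H](Cc1ccc(OCc2ccccc2)c(OCc2ccccc2)c1)C(=O)OCc1ccccc1
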